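The earlier runs and the new flask are simulated with made-up constants; the scatter is artificial.

The red run, charged with 3.00 equivalents of reagent per substrate, reaches 33.4% tetra adduct at 3.00 h and is still climbing. The teal flask, charged with 1.50 equivalents, stands flat from 3.00 h to 20.0 h at a mean reading of 8.45%.

all flasks: substrate 0.019 M; temperature 90 °C

| charge | reagent | remark | time |
|---|---|---|---|
| teal | 0.0285 M | the very flask that is asked about, followed so far |  |
| red | 0.057 M | run made earlier |  |
| flask | 0.0285 M |  | 30 h |

| run | time / h | tetra adduct / % |
|---|---|---|
| teal | 1.00 | 4.6 |
| teal | 3.00 | 8.3 |
| teal | 5.00 | 8.0 |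
| teal | 8.00 | 8.6 |
| teal | 10.0 | 8.8 |
| teal | 15.0 | 8.3 |
| teal | 20.0 | 8.7 |
| red | 0.417 | 11.0 |
| red | 0.833 | 19.5 |
| red | 1.33 | 25.0 |
| red | 1.50 | 26.5 |
| red | 2.00 | 30.1 |
| red | 2.50 | 32.1 |
| red | 3.00 | 33.4 |

(standard deviation of a reading: 0.3 percentage points)

- Thursday's: change nothing and wait 15 h more
- Sunday's: at 30 h raise the temperature by 15 K, then wait 15 h
- Friday's: at 30 h take out 90% of the tetra adduct then present, then wait 15 h
- Wednesday's: at 30 h add reagent, 100% of the amount charged, then wait 15 h

- removed tetra adduct is counted in
- additions bring no volume worth counting
- the earlier runs do not show what temperature does; that part of a forecast is a guess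

- tetra adduct, in percent of the substrate first charged, at 30 h
- the option that brings most further tetra adduct ("none" if no option brings more than 2 percentage points) (Thursday's / Sunday's / Friday's / Wednesday's / none)
- tetra adduct present, with what was taken out counted in, in percent of the substrate first charged, after Sunday's
- tetra adduct present, with what was taken out counted in, in percent of the substrate first charged, after Wednesday's

The last gains of the red run shrink from 2 percentage points to 1.3 points per equal interval, and summing that shrinking series puts its plateau, as a reading, near 35.8%. The teal flask does not stop for want of substrate, because the red run makes more tetra adduct from the same substrate charge, so this reckoning reads the reagent as the limiting reagent.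

The ledger runs in equivalents of reagent per substrate and counts 4 reagent units in each tetra adduct, as the name says. Of the 1.50 charged to the teal flask, tetra adduct holds 0.338, which is 22.5% of the charge, and the other 1.16 stand in forms no reading shows. Of the further 1.50 in the red run, tetra adduct takes 1.09, or 72.9%, so in these readings the further equivalents show a larger share in tetra adduct than the first ones.

Dividing the rate of tetra adduct formation by the rate of reagent loss removes time, and this reckoning carries 18 points per equivalent: the marginal yield, tetra adduct gained per further equivalent of reagent between these two charges, at this substrate charge. The flat readings put the teal flask at 8.45% at 30 h. Wednesday's charge of 100% should carry it to 35.8%, while the other options add no reagent, and Sunday's stays a guess at 8.45%.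

The forecast gives 8.5% at 30 h, Wednesday's as the best option, 8.6% after Sunday's and 16.5% after Wednesday's, reasoning that “a second charge gives about another 8%, slightly less for used substrate”. It parts from this reckoning on Wednesday's value.

    substrate + reagent → first product + by-product (k = 0.0490 /M/s, Ea = 49.0 kJ/mol)
    reagent + first product → bis adduct + by-product (k = 0.00680 /M/s, Ea = 77.0 kJ/mol)
    reagent + bis adduct → triple product + by-product (k = 0.130 /M/s, Ea = 47.0 kJ/mol)
    reagent + triple product → tetra adduct + by-product (k = 0.120 /M/s, Ea = 61.0 kJ/mol)
    substrate + bis adduct → side product (k = 0.00240 /M/s, Ea = 65.0 kJ/mol)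
    tetra adduct ⇌ isomer of the product (K = 0.730, k = 0.00120 /s, Ea = 100 kJ/mol, ΔH = −35.0 kJ/mol)
    (constants at 90 °C)

The teal flask gives 8.53% at 30 h, 10.1% after Sunday's and 37.5% after Wednesday's, and Wednesday's brings 29 points more. The red run, taken to the same 30 h, holds 37.4%. For a further flask, charged from the start with more reagent and the same substrate, the marginal yield of 18 points per equivalent asks for 1.78 equivalents to lift tetra adduct at 30 h by 5 points, and that flask shows this rise at 1.79 equivalents of reagent.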